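**Retrosynthetic overview**

1. The target is a 2,3-dihydro-4H-pyran-4-one (ring A: O1, C2, C3, C4, C4a, C8a) fused through C4a=C8a to a δ-lactone (ring B: C4a, C5, C6, O7, C8, C8a); systematic name (2S,6S)-6-decyl-2-heptyl-2,3,5,6-tetrahydropyrano[2,3-c]pyran-4,8-dione.
2. Enabling feature: in ring A the segment O1–C2(heptyl)–C3H2–C4(=O) is a 3-hydroxyacyl unit whose two ends (O1 and C4) sit on the two carbons of C4a=C8a, and that bond is the enol C=C of an α-keto-δ-lactone (C8a is the keto carbon next to lactone C8, C4a the nucleophilic carbon). Ring A is therefore a β-lactone (O1, C2, C3, C4) with C4a=C8a inserted into its acyl–oxygen bond.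
3. Key disconnection: C4–C4a and O1–C8a, giving (S)-4-heptyloxetan-2-one 6 and the enol of the (S)-α-keto-δ-lactone 17; ring A is made last, by a four- to six-membered ring expansion driven by release of β-lactone strain.
4. Lactone 6 comes from (S)-epichlorohydrin through (S)-2-heptyloxirane and ring-expanding carbonylation, so the same oxacycle grows from three to four to six members. Lactone 17 comes from (S)-epichlorohydrin through (S)-2-decyloxirane, propiolate opening, hydrogenation/lactonisation, α-hydroxylation and oxidation.
5. Order of ring formation: four-membered precursor of ring A (step 3), ring B (step 7), ring A (step 10); both stereocentres originate from (S)-epichlorohydrin and their C–O bonds are never broken.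

Key step: step 10

Remark: compound 17 is written as its enol (3-hydroxy-5,6-dihydro-2H-pyran-2-one), the tautomer expected to dominate for an α-keto-δ-lactone; the keto form is the same compound.

**Route**

Step 1
Reactants: 1 (S)-epichlorohydrin [(S)-2-(chloromethyl)oxirane]; 2 n-hexylmagnesium bromide
Product: 3 (S)-1-chlorononan-2-ol
Conditions: n-C6H13MgBr (1.2 equiv), CuI (10 mol%), THF, −40 → −20 °C; aq. HCl quench
Reagents that add atoms: n-hexylmagnesium bromide (2), CCCCCC[Mg]Br
Why: Copper-catalysed Grignard opening of a terminal epoxide; the organocopper species should attack the unsubstituted epoxide carbon much faster than it displaces chloride, so the C–O bond of the stereocentre is untouched and the (S) configuration of 1 is carried into 3.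

Step 2
Reactants: 3 (S)-1-chlorononan-2-ol
Product: 4 (S)-2-heptyloxirane
Conditions: NaOH (powdered), Et2O, 0 °C → rt
Reagents that add atoms: none
Why: Intramolecular Williamson etherification (3-exo-tet) of the chlorohydrin alkoxide; the stereocentre is not a reacting centre, so the (S)-epoxide should result.

Step 3
Reactants: 4 (S)-2-heptyloxirane; 5 carbon monoxide
Product: 6 (S)-4-heptyloxetan-2-one
Conditions: CO (60 bar), [(salph)Al(THF)2][Co(CO)4] (1 mol%; salph = N,N′-bis(3,5-di-tert-butylsalicylidene)-1,2-phenylenediaminate), DME, 50 °C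
Reagents that add atoms: carbon monoxide (5), [C-]#[O+]
Why: Ring-expanding carbonylation of an epoxide by a Lewis acid/tetracarbonylcobaltate ion pair; the cobaltate opens the activated epoxide at the CH2 terminus, CO inserts and the alkoxide captures the acyl, so the stereocentre keeps its C–O bond and its configuration.

Step 4
Reactants: 1 (S)-epichlorohydrin; 7 n-nonylmagnesium bromide
Product: 8 (S)-1-chlorododecan-2-ol
Conditions: n-C9H19MgBr (1.2 equiv), CuI (10 mol%), THF, −40 → −20 °C; aq. HCl quench
Reagents that add atoms: n-nonylmagnesium bromide (7), CCCCCCCCC[Mg]Br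
Why: Same copper-catalysed Grignard opening of the epoxide terminus as in step 1; the stereocentre of 1 is carried over unchanged.

Step 5
Reactants: 8 (S)-1-chlorododecan-2-ol
Product: 9 (S)-2-decyloxirane
Conditions: NaOH (powdered), Et2O, 0 °C → rt
Reagents that add atoms: none
Why: Intramolecular Williamson etherification of the chlorohydrin, as in step 2, with the stereocentre untouched.

Step 6
Reactants: 9 (S)-2-decyloxirane; 10 ethyl propiolate
Product: 12 ethyl (S)-5-hydroxypentadec-2-ynoate, via ethyl 3-lithiopropiolate 11 (not isolated)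
Conditions: 10 (2 equiv), n-BuLi, THF, −78 °C; BF3·OEt2; then 9, −78 °C; AcOH quench
Reagents that add atoms: ethyl propiolate (10), C#CC(=O)OCC
Why: BF3-promoted alkynylation of a terminal epoxide by a lithium acetylide at the CH2 terminus; it installs the complete five-carbon hydroxy-acid chain of ring B without touching the stereocentre.

Step 7
Reactants: 12 ethyl (S)-5-hydroxypentadec-2-ynoate
Product: 14 (S)-6-decyltetrahydro-2H-pyran-2-one, via saturated hydroxy ester 13 (not isolated)
Conditions: H2 (1 atm), Pd/C, EtOAc, rt; filter; then TsOH·H2O (cat.), PhMe, 60 °C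
Reagents that add atoms: none
Why: Heterogeneous hydrogenation of the alkyne to the saturated 5-hydroxy ester followed by acid-catalysed lactonisation (6-exo-trig acyl substitution, loss of ethanol); the carbinol centre is not involved.

Step 8
Reactants: 14 (S)-6-decyltetrahydro-2H-pyran-2-one
Product: 16 (6S)-6-decyl-3-hydroxytetrahydro-2H-pyran-2-one (both C3 epimers), via potassium enolate 15 (not isolated)
Conditions: KN(SiMe3)2 (1.1 equiv), THF, −78 °C; then 2-(phenylsulfonyl)-3-phenyloxaziridine, −78 °C; AcOH quench
Reagents that add atoms: 2-(phenylsulfonyl)-3-phenyloxaziridine, O=S(=O)(c1ccccc1)N1OC1c1ccccc1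
Why: Electrophilic α-hydroxylation of a lactone enolate by an N-sulfonyloxaziridine; the new C3 centre is expected as a mixture of epimers, which is harmless because C3 becomes sp2 in the next step.

Step 9
Reactants: 16 (6S)-6-decyl-3-hydroxytetrahydro-2H-pyran-2-one
Product: 17 (S)-6-decyl-3-hydroxy-5,6-dihydro-2H-pyran-2-one
Conditions: Dess–Martin periodinane (1.1 equiv), CH2Cl2, 0 °C → rt
Reagents that add atoms: none
Why: Hypervalent-iodine oxidation of the secondary α-hydroxy lactone to the α-keto lactone, which should tautomerise to the conjugated, hydrogen-bonded enol; both C3 epimers converge on one compound.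

Step 10
Reactants: 17 (S)-6-decyl-3-hydroxy-5,6-dihydro-2H-pyran-2-one; 6 (S)-4-heptyloxetan-2-one
Product: 20 (2S,6S)-6-decyl-2-heptyl-2,3,5,6-tetrahydropyrano[2,3-c]pyran-4,8-dione, via lithium enolate 18 (not isolated), via ring-opened C-acyl adduct 19 (not isolated)
Conditions: LiN(SiMe3)2 (1.0 equiv), THF, −78 °C; 6 (1.1 equiv), −78 °C → rt; then CF3CO2H (excess), CH2Cl2, rt
Reagents that add atoms: (S)-4-heptyloxetan-2-one (6), CCCCCCC[C@H]1CC(=O)O1
Why: Proposed new method: the lithium enolate 18 of the α-keto lactone, a ketone-type enolate that is carbon-nucleophilic at C4 of the lactone, should add to the strained acyl carbon of β-lactone 6, the tetrahedral intermediate should collapse with acyl–oxygen cleavage, and proton transfer from the new 2,4-diketo ester to the liberated alkoxide gives the stabilised enolate of 19; on acidification the secondary hydroxyl closes onto the α-keto carbon and water is lost, so that the enol C=C of 17 is formally inserted into the C(=O)–O bond of the four-membered ring, which grows to the six-membered dihydropyranone. The closest known reaction types are the Claisen acylation of lithium ester and ketone enolates by β-lactones (giving δ-hydroxy-β-keto compounds) and the acid cyclodehydration of δ-hydroxy-β-diketones to 2,3-dihydro-4H-pyran-4-ones. The only ring closed is ring A, by 6-exo-trig hemiketalisation at the keto carbon (equivalently addition–elimination on its enol) followed by dehydration. No stereocentre is created: C2 keeps the configuration of 6 because its C–O bond is never broken, and C6 comes unchanged from 17. The step needs acyl–oxygen rather than alkyl–oxygen opening of 6 (favoured by the lithium counter-ion in THF and the secondary β-carbon), C- rather than O-acylation (O-acylation should be reversible because the β-alkoxy enol ester can reclose to the β-lactone, whereas C-acylation is made irreversible by the proton transfer), and dehydration without β-elimination of the β-hydroxy ketone (mild acid at room temperature, favourable six-membered closure).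

**Compound list**

1 | (S)-epichlorohydrin [(S)-2-(chloromethyl)oxirane] | ClC[C@@H]1CO1 | starting material
2 | n-hexylmagnesium bromide | CCCCCC[Mg]Br | starting material
3 | (S)-1-chlorononan-2-ol | ClC[C@@H](O)CCCCCCC | intermediate
4 | (S)-2-heptyloxirane | CCCCCCC[C@H]1CO1 | intermediate
5 | carbon monoxide | [C-]#[O+] | starting material
6 | (S)-4-heptyloxetan-2-one | CCCCCCC[C@H]1CC(=O)O1 | intermediate
7 | n-nonylmagnesium bromide | CCCCCCCCC[Mg]Br | starting material
8 | (S)-1-chlorododecan-2-ol | ClC[C@@H](O)CCCCCCCCCC | intermediate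
9 | (S)-2-decyloxirane | CCCCCCCCCC[C@H]1CO1 | intermediate
10 | ethyl propiolate | C#CC(=O)OCC | starting material
11 | ethyl 3-lithiopropiolate | [Li]C#CC(=O)OCC | intermediate (not isolated)
12 | ethyl (S)-5-hydroxypentadec-2-ynoate | CCCCCCCCCC[C@H](O)CC#CC(=O)OCC | intermediate
13 | ethyl (S)-5-hydroxypentadecanoate | CCCCCCCCCC[C@H](O)CCCC(=O)OCC | intermediate (not isolated)
14 | (S)-6-decyltetrahydro-2H-pyran-2-one | CCCCCCCCCC[C@H]1CCCC(=O)O1 | intermediate
15 | potassium enolate of 14 | [K+].CCCCCCCCCC[C@H]1CCC=C([O-])O1 | intermediate (not isolated)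
16 | (6S)-6-decyl-3-hydroxytetrahydro-2H-pyran-2-one (C3 epimers) | CCCCCCCCCC[C@H]1CCC(O)C(=O)O1 | intermediate
17 | (S)-6-decyl-3-hydroxy-5,6-dihydro-2H-pyran-2-one | CCCCCCCCCC[C@H]1CC=C(O)C(=O)O1 | intermediate
18 | lithium enolate of 17 | [Li+].CCCCCCCCCC[C@H]1CC=C([O-])C(=O)O1 | intermediate (not isolated)
19 | (S)-6-decyl-3-hydroxy-4-[(S)-3-hydroxydecanoyl]-5,6-dihydro-2H-pyran-2-one | CCCCCCCCCC[C@H]1CC(C(=O)C[C@@H](O)CCCCCCC)=C(O)C(=O)O1 | intermediate (not isolated)
20 | (2S,6S)-6-decyl-2-heptyl-2,3,5,6-tetrahydropyrano[2,3-c]pyran-4,8-dione | CCCCCCCCCC[C@H]1CC2=C(O[C@@H](CCCCCCC)CC2=O)C(=O)O1 | target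

**Step count and risks**

Total steps: 10 (steps 1–3 give 6, steps 4–9 give 17, step 10 joins them).
Longest linear sequence: 7 steps (steps 4–10, from 1).

Steps most likely to fail:

1. Step 10 (Proposed new method). What may go wrong:
- the enolate may open the β-lactone at the alkyl carbon by SN2 (alkyl–oxygen cleavage) instead of at the acyl carbon;
- the sequence may stall at reversible O-acylation;
- excess base may deprotonate C5 of the dihydropyranone and trigger eliminative opening of ring B;
- in the acid stage, β-elimination of the β-hydroxy ketone and re-addition would erode the C2 configuration.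

Fallback, using known reactions only and closing ring B by a tethered oxalate Dieckmann condensation; it sets out from 6 and 9 and comes back to the route at 20. Lactone 6 would be opened at the acyl carbon with MeNH(OMe)·HCl/Me2AlCl (CH2Cl2) to give (S)-3-hydroxy-N-methoxy-N-methyldecanamide F1, which is silylated (tert-butyldimethylsilyl chloride, imidazole, DMF) to (S)-3-[(tert-butyldimethylsilyl)oxy]-N-methoxy-N-methyldecanamide F2. MeMgBr (THF, 0 °C) would give (S)-4-[(tert-butyldimethylsilyl)oxy]undecan-2-one F3, which is condensed with 1,1-dimethylhydrazine to its N,N-dimethylhydrazone F4. Kinetic deprotonation at the methyl group (LiN(iPr)2, THF, −78 → 0 °C) and opening of epoxide 9 at its CH2 terminus would give the γ-hydroxy hydrazone F5. Hydrolysis (aqueous CuCl2, THF) would free (8S,13S)-8-[(tert-butyldimethylsilyl)oxy]-13-hydroxytricosan-10-one F6, which may sit partly as its cyclic hemiketal. Acylation of the free hydroxyl with ethyl oxalyl chloride (pyridine, CH2Cl2, 0 °C) gives the mixed ethyl oxalate F7. Dieckmann condensation (LiN(SiMe3)2, THF, −78 → 0 °C) should then close ring B, because only the ketone α-carbon on the tether side can reach the distal oxalate carbonyl through a six-membered transition state; this gives the silyl ether of 19, (S)-4-{(S)-3-[(tert-butyldimethylsilyl)oxy]decanoyl}-6-decyl-3-hydroxy-5,6-dihydro-2H-pyran-2-one F8. Aqueous HF in MeCN would remove the silyl group and effect the same cyclodehydration to 20.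

2. Step 9. What may go wrong: over-oxidation of the electron-rich enol product by the periodinane, and aldol-type self-condensation of the keto tautomer during isolation.

Fallback, which oxidises the alkene before the enol exists and ends with a non-oxidative dehydration; it sets out from 12 and comes back at 17. Semi-hydrogenation of 12 (H2, Pd/CaCO3 poisoned with Pb(OAc)2, quinoline, EtOAc) would give ethyl (S,Z)-5-hydroxypentadec-2-enoate F9, which lactonises (cat. TsOH, PhMe) to (S)-6-decyl-5,6-dihydro-2H-pyran-2-one F10. cis-Dihydroxylation (OsO4 cat., N-methylmorpholine N-oxide, acetone/H2O) gives (6S)-6-decyl-3,4-cis-dihydroxytetrahydro-2H-pyran-2-one F11; the face of attack is irrelevant. Acid-catalysed β-elimination of the C4 hydroxyl (TsOH, PhMe, reflux, water removal) leads directly to enol 17.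

3. Step 8. What may go wrong: addition of the enolate to the N-sulfonyl imine by-product, Claisen self-condensation of the lactone enolate, and incomplete conversion.

Fallback, which avoids a strong-base enolate and introduces the keto oxygen by enamine cleavage; it sets out from 14 and comes back at 17, bypassing 16. Condensation of 14 with tert-butoxybis(dimethylamino)methane (neat, 90 °C) would give (S,E)-6-decyl-3-[(dimethylamino)methylidene]tetrahydro-2H-pyran-2-one F12. Sensitised photo-oxygenation (O2, rose bengal, hν, CH2Cl2, −78 °C) cleaves the enamine C=C through a dioxetane to give 17.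

**Further compounds**

F1 | step 10 | (S)-3-hydroxy-N-methoxy-N-methyldecanamide | CCCCCCC[C@H](O)CC(=O)N(C)OC
F2 | step 10 | (S)-3-[(tert-butyldimethylsilyl)oxy]-N-methoxy-N-methyldecanamide | CCCCCCC[C@H](O[Si](C)(C)C(C)(C)C)CC(=O)N(C)OC
F3 | step 10 | (S)-4-[(tert-butyldimethylsilyl)oxy]undecan-2-one | CCCCCCC[C@H](O[Si](C)(C)C(C)(C)C)CC(C)=O
F4 | step 10 | N,N-dimethylhydrazone of (S)-4-[(tert-butyldimethylsilyl)oxy]undecan-2-one | CCCCCCC[C@H](O[Si](C)(C)C(C)(C)C)CC(C)=NN(C)C
F5 | step 10 | N,N-dimethylhydrazone of (8S,13S)-8-[(tert-butyldimethylsilyl)oxy]-13-hydroxytricosan-10-one | CCCCCCC[C@H](O[Si](C)(C)C(C)(C)C)CC(CC[C@@H](O)CCCCCCCCCC)=NN(C)C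
F6 | step 10 | (8S,13S)-8-[(tert-butyldimethylsilyl)oxy]-13-hydroxytricosan-10-one | CCCCCCC[C@H](O[Si](C)(C)C(C)(C)C)CC(=O)CC[C@@H](O)CCCCCCCCCC
F7 | step 10 | ethyl (8S,13S)-8-[(tert-butyldimethylsilyl)oxy]-10-oxotricosan-13-yl oxalate | CCCCCCC[C@H](O[Si](C)(C)C(C)(C)C)CC(=O)CC[C@@H](OC(=O)C(=O)OCC)CCCCCCCCCC
F8 | step 10 | (S)-4-{(S)-3-[(tert-butyldimethylsilyl)oxy]decanoyl}-6-decyl-3-hydroxy-5,6-dihydro-2H-pyran-2-one | CCCCCCCCCC[C@H]1CC(C(=O)C[C@@H](O[Si](C)(C)C(C)(C)C)CCCCCCC)=C(O)C(=O)O1
F9 | step 9 | ethyl (S,Z)-5-hydroxypentadec-2-enoate | CCCCCCCCCC[C@H](O)C/C=C\C(=O)OCC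
F10 | step 9 | (S)-6-decyl-5,6-dihydro-2H-pyran-2-one | CCCCCCCCCC[C@H]1CC=CC(=O)O1
F11 | step 9 | (6S)-6-decyl-3,4-cis-dihydroxytetrahydro-2H-pyran-2-one | CCCCCCCCCC[C@H]1CC(O)C(O)C(=O)O1
F12 | step 8 | (S,E)-6-decyl-3-[(dimethylamino)methylidene]tetrahydro-2H-pyran-2-one | CCCCCCCCCC[C@H]1CC/C(=C\N(C)C)C(=O)O1
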